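**Strategy.** Ring A is disconnected across C1–C10 and C2–C3 (drimane-type numbering). Its unsubstituted C1–C2 ethano unit comes from phenyl vinyl sulfone, which adds in a Diels–Alder reaction to the ring B dienone 15, a 2-isopropenylcyclohex-2-enone (diene C3=C4–C5=C10) that already holds C8, C9 and the arylmethyl group. One operation closes ring A, sets C10 and leaves a Δ4-6-ketone, the retron of the C4 gem-dimethyl/C5=C6 pair (conjugate methylation, enol phosphate reduction). Dienone 15 is made from (R)-pulegone by double α′-alkylation, dehydrogenation and 1,3-carbonyl transposition; formylation, sulfation and fluoride deprotection finish the arene.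

Key step: step 11

Remark (numbering and abbreviations): ring A = C1–C2–C3–C4–C5–C10, ring B = C5–C6–C7–C8–C9–C10, C11 = benzylic CH2 on C9, arene C1′–C6′ with C11 on C1′. SEM = [2-(trimethylsilyl)ethoxy]methyl; Ar = 2-(benzyloxy)-4,5-bis(SEM-oxy)phenyl; Dec = (1R,2R,8aS)-1,2,5,5-tetramethyl-1,2,3,5,6,7,8,8a-octahydronaphthalen-1-yl.

Remark (undefined centres): C6 in 11–14 and the sulfonyl-bearing C2 in 17–19 are expected as epimeric mixtures that converge in steps 10 and 13; they are left undefined in the SMILES.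

Remark (sulfate form): the aryl hydrogen sulfates 23 and 24 are written as free acids, as in the target; in practice they would be handled as salts and acidified only at isolation.

**Step 1**
Reactants: 1 2,4,5-trihydroxybenzaldehyde
Product: 2 2-hydroxy-4,5-bis(SEM-oxy)benzaldehyde
Conditions: SEMCl (2.1 equiv), i-Pr2NEt, CH2Cl2, 0 °C
Reagents that add atoms: 2-(trimethylsilyl)ethoxymethyl chloride, ClCOCC[Si](C)(C)C
Why: O-alkylation (SEM acetal protection) should stop at the 4- and 5-hydroxyls, because the 2-hydroxyl is held in an intramolecular hydrogen bond to the formyl group and is the least nucleophilic.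

**Step 2**
Reactants: 2 2-hydroxy-4,5-bis(SEM-oxy)benzaldehyde
Product: 3 2-(benzyloxy)-4,5-bis(SEM-oxy)benzaldehyde
Conditions: BnBr, K2CO3, DMF, 50 °C
Reagents that add atoms: benzyl bromide, BrCc1ccccc1
Why: Williamson ether synthesis on the remaining chelated phenol under warm carbonate conditions.

**Step 3**
Reactants: 3 2-(benzyloxy)-4,5-bis(SEM-oxy)benzaldehyde
Product: 4 ArCH2OH, [2-(benzyloxy)-4,5-bis(SEM-oxy)phenyl]methanol
Conditions: NaBH4, MeOH/THF, 0 °C
Reagents that add atoms: none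
Why: Borohydride reduction of the aryl aldehyde to the benzylic alcohol; nothing else in the molecule is reducible.

**Step 4**
Reactants: 4 ArCH2OH
Product: 5 ArCH2Br, 1-(benzyloxy)-2-(bromomethyl)-4,5-bis(SEM-oxy)benzene
Conditions: CBr4, PPh3, CH2Cl2, −20 °C; crude 5 used at once
Reagents that add atoms: carbon tetrabromide, BrC(Br)(Br)Br
Why: Appel bromination runs under neutral conditions that the acid-labile SEM acetals tolerate; the electron-rich benzylic bromide is not stored.

**Step 5**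
Reactants: 6 (R)-(+)-pulegone; 5 ArCH2Br
Product: 7 (2S,3R)-2-(ArCH2)-3-methyl-6-(propan-2-ylidene)cyclohexan-1-one
Conditions: LDA, THF, −78 °C; then 5, DMPU, −78 → −20 °C
Reagents that add atoms: none
Why: Kinetic α′-deprotonation gives the cross-conjugated enolate at C9 and SN2 enolate alkylation should place the arylmethyl group trans to the C8 methyl (this centre is made planar again in step 6).

**Step 6**
Reactants: 7 (2S,3R)-2-(ArCH2)-3-methyl-6-(propan-2-ylidene)cyclohexan-1-one
Product: 8 (2R,3R)-2-(ArCH2)-2,3-dimethyl-6-(propan-2-ylidene)cyclohexan-1-one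
Conditions: LDA, THF, −78 → −40 °C; then MeI, DMPU, −78 → 0 °C
Reagents that add atoms: iodomethane, CI
Why: Enolate alkylation; in the fully substituted C9 enolate, A(1,2) strain with the arylmethyl group holds the C8 methyl pseudoaxial, so MeI should add axially to the opposite face and give the quaternary centre with CH3 trans and ArCH2 cis to the C8 methyl (9R).

**Step 7**
Reactants: 8 (2R,3R)-2-(ArCH2)-2,3-dimethyl-6-(propan-2-ylidene)cyclohexan-1-one
Product: 10 (5R,6R)-6-(ArCH2)-5,6-dimethyl-2-(prop-1-en-2-yl)cyclohex-2-en-1-one, via trimethylsilyl dienol ether 9 (not isolated)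
Conditions: LDA, THF, −78 → 0 °C; TMSCl, −78 °C; then Pd(OAc)2 (1.05 equiv), MeCN, rt
Reagents that add atoms: none
Why: With C9 quaternary the only acidic hydrogens are on the isopropylidene methyls, so γ-deprotonation and O-silylation give the silyloxy diene, and Saegusa–Ito oxidation (β-hydride elimination from the C5-bound palladium enolate, which has hydrogens only on C6) should give the cross-conjugated 2-isopropenyl enone.

**Step 8**
Reactants: 10 (5R,6R)-6-(ArCH2)-5,6-dimethyl-2-(prop-1-en-2-yl)cyclohex-2-en-1-one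
Product: 11 (5R,6R)-6-(ArCH2)-2,3-epoxy-5,6-dimethyl-2-(prop-1-en-2-yl)cyclohexan-1-one
Conditions: 30% H2O2, NaOH, MeOH, 0 °C
Reagents that add atoms: hydrogen peroxide, OO
Why: Weitz–Scheffer nucleophilic epoxidation attacks only the enone C5=C6 bond, since the isopropenyl group is not polarised by the carbonyl; the epoxide configuration is lost in steps 9 and 10.

**Step 9**
Reactants: 11 (5R,6R)-6-(ArCH2)-2,3-epoxy-5,6-dimethyl-2-(prop-1-en-2-yl)cyclohexan-1-one
Product: 14 (4R,5R)-4-(ArCH2)-4,5-dimethyl-2-(prop-1-en-2-yl)cyclohex-2-en-1-ol, via epoxy hydrazone 12 (not isolated), via alkenyldiazene 13 (not isolated)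
Conditions: N2H4·H2O, AcOH (cat.), MeOH, 0 °C → rt
Reagents that add atoms: none
Why: Wharton transposition: the hydrazone opens the epoxide to an alkenyldiazene that loses N2, which moves the oxygen to C6 and the double bond to C5=C10 without touching C8 or C9.

**Step 10**
Reactants: 14 (4R,5R)-4-(ArCH2)-4,5-dimethyl-2-(prop-1-en-2-yl)cyclohex-2-en-1-ol
Product: 15 (4R,5R)-4-(ArCH2)-4,5-dimethyl-2-(prop-1-en-2-yl)cyclohex-2-en-1-one
Conditions: Dess–Martin periodinane, NaHCO3, CH2Cl2, 0 °C; used at once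
Reagents that add atoms: none
Why: Dess–Martin oxidation of the allylic alcohol gives the cross-conjugated dienone and removes the C6 stereocentre; immediate use should limit dimerisation.

**Step 11**
Reactants: 15 (4R,5R)-4-(ArCH2)-4,5-dimethyl-2-(prop-1-en-2-yl)cyclohex-2-en-1-one; 16 phenyl vinyl sulfone
Product: 17 (3R,4R,4aS)-4-(ArCH2)-3,4,8-trimethyl-6-(phenylsulfonyl)-3,4,4a,5,6,7-hexahydronaphthalen-1(2H)-one (drimane numbering: 8R,9R,10S; C4 methyl, C4=C5, C6 ketone, PhSO2 on C2)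
Conditions: 16 (4 equiv), BHT (cat.), toluene, 120 °C, sealed tube
Reagents that add atoms: none
Why: Concerted, asynchronous thermal [4+2] cycloaddition of the s-cis diene C3=C4–C5=C10 of 15 with the sulfonyl-activated alkene 16; the closest known type is the Diels–Alder reaction of 2-acyl-1,3-dienes, with phenyl vinyl sulfone serving as an ethylene equivalent. Ring A is closed by intermolecular [4+2] annulation onto ring B, forming C1–C10 and C2–C3 suprafacially on both partners, and the new C4=C5 bond emerges conjugated with the C6 ketone. The one new stereocentre that matters, C10, is set by the π-face attacked: attack anti to the pseudoaxial arylmethyl group on C9 lets the C8 methyl stay equatorial, whereas attack on the other face forces a syn-axial contact between the forming C10–C1 bond and the C8 methyl, so C1 should enter trans to both (10S). The sulfonyl-bearing carbon should be C2, because the CH2 end of the dienophile prefers the hindered C10 terminus; its configuration does not matter, since the sulfone is removed in step 13. The step needs reactivity at a diene terminus next to a quaternary carbon and π-facial selectivity; the 2,3-disubstituted diene with ready access to the s-cis form, excess dienophile and the ring B conformational bias described above are expected to secure both.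

**Step 12**
Reactants: 17 Diels–Alder adduct (Δ4-6-ketone)
Product: 19 diethyl [(3R,4R,4aS)-4-(ArCH2)-3,4,8,8-tetramethyl-6-(phenylsulfonyl)-2,3,4,4a,5,6,7,8-octahydronaphthalen-1-yl] phosphate, via lithium enolate 18 (not isolated)
Conditions: Me2CuLi (from CuI and MeLi, 3 equiv), Et2O, −20 → 0 °C; then ClP(O)(OEt)2, Et3N, HMPA, 0 °C → rt
Reagents that add atoms: lithium dimethylcuprate, [Li+].C[Cu-]C; diethyl chlorophosphate, CCOP(=O)(Cl)OCC
Why: Cuprate 1,4-addition to the s-cis alkylidene-ketone enone (the pulegone-type case) should create the C4 gem-dimethyl carbon, and O-phosphorylation of the regiodefined enolate fixes the double bond at C5=C6.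

**Step 13**
Reactants: 19 enol phosphate
Product: 20 2-(DecCH2)-4,5-bis(SEM-oxy)phenol
Conditions: Li, NH3(l), THF, t-BuOH, −78 °C; NH4Cl
Reagents that add atoms: none
Why: Dissolving-metal reduction should cleave the enol phosphate C–O bond to the C5=C6 alkene, the sulfone C–S bond (reductive desulfonylation) and the benzyl ether in one operation; the isolated trisubstituted alkene and the phenoxide ring formed on debenzylation resist reduction.

**Step 14**
Reactants: 20 2-(DecCH2)-4,5-bis(SEM-oxy)phenol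
Product: 22 2-hydroxy-3-(DecCH2)-5,6-bis(SEM-oxy)benzaldehyde, via hydroxymethylphenol 21 (not isolated)
Conditions: MgCl2, Et3N, (CH2O)n, MeCN, reflux
Reagents that add atoms: paraformaldehyde (as formaldehyde), C=O
Why: Casnati–Skattebøl ortho-formylation: the magnesium phenoxide delivers formaldehyde to its only free ortho position, C3′, and a second formaldehyde oxidises the hydroxymethyl intermediate by hydride transfer.

**Step 15**
Reactants: 22 2-hydroxy-3-(DecCH2)-5,6-bis(SEM-oxy)benzaldehyde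
Product: 23 2-formyl-6-(DecCH2)-3,4-bis(SEM-oxy)phenyl hydrogen sulfate
Conditions: SO3·pyridine, pyridine, 50 °C
Reagents that add atoms: sulfur trioxide–pyridine complex, [O-]S(=O)(=O)[n+]1ccccc1
Why: O-sulfation of the only free phenol with the amine–SO3 complex; the basic medium keeps the sulfate monoester from hydrolysing.

**Step 16**
Reactants: 23 2-formyl-6-(DecCH2)-3,4-bis(SEM-oxy)phenyl hydrogen sulfate
Product: 24 target, 2-formyl-3,4-dihydroxy-6-(DecCH2)phenyl hydrogen sulfate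
Conditions: TBAF, THF/DMPU, 50 °C, argon; then cold 0.5 M HCl to pH 2
Reagents that add atoms: none
Why: Fluoride attack on silicon fragments both SEM ethers (loss of ethene and formaldehyde) under non-acidic conditions that the aryl sulfate monoester, the aldehyde and the C5=C6 alkene should tolerate.

**Compound list**

1 | 2,4,5-trihydroxybenzaldehyde | O=Cc1cc(O)c(O)cc1O | starting material
2 | 2-hydroxy-4,5-bis(SEM-oxy)benzaldehyde | O=Cc1cc(OCOCC[Si](C)(C)C)c(OCOCC[Si](C)(C)C)cc1O | intermediate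
3 | 2-(benzyloxy)-4,5-bis(SEM-oxy)benzaldehyde | O=Cc1cc(OCOCC[Si](C)(C)C)c(OCOCC[Si](C)(C)C)cc1OCc1ccccc1 | intermediate
4 | ArCH2OH, [2-(benzyloxy)-4,5-bis(SEM-oxy)phenyl]methanol | OCc1cc(OCOCC[Si](C)(C)C)c(OCOCC[Si](C)(C)C)cc1OCc1ccccc1 | intermediate
5 | ArCH2Br, 1-(benzyloxy)-2-(bromomethyl)-4,5-bis(SEM-oxy)benzene | BrCc1cc(OCOCC[Si](C)(C)C)c(OCOCC[Si](C)(C)C)cc1OCc1ccccc1 | intermediate
6 | (R)-(+)-pulegone, (5R)-5-methyl-2-(propan-2-ylidene)cyclohexan-1-one | C[C@@H]1CCC(=C(C)C)C(=O)C1 | starting material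
7 | (2S,3R)-2-(ArCH2)-3-methyl-6-(propan-2-ylidene)cyclohexan-1-one (ArCH2 trans to CH3) | C[C@@H]1CCC(=C(C)C)C(=O)[C@H]1Cc1cc(OCOCC[Si](C)(C)C)c(OCOCC[Si](C)(C)C)cc1OCc1ccccc1 | intermediate
8 | (2R,3R)-2-(ArCH2)-2,3-dimethyl-6-(propan-2-ylidene)cyclohexan-1-one (ArCH2 cis to the C3 methyl) | C[C@@H]1CCC(=C(C)C)C(=O)[C@]1(C)Cc1cc(OCOCC[Si](C)(C)C)c(OCOCC[Si](C)(C)C)cc1OCc1ccccc1 | intermediate
9 | {[(5R,6R)-6-(ArCH2)-5,6-dimethyl-2-(prop-1-en-2-yl)cyclohex-1-en-1-yl]oxy}trimethylsilane (not isolated) | C[C@@H]1CCC(C(C)=C)=C(O[Si](C)(C)C)[C@]1(C)Cc1cc(OCOCC[Si](C)(C)C)c(OCOCC[Si](C)(C)C)cc1OCc1ccccc1 | intermediate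
10 | (5R,6R)-6-(ArCH2)-5,6-dimethyl-2-(prop-1-en-2-yl)cyclohex-2-en-1-one | C[C@@H]1CC=C(C(C)=C)C(=O)[C@]1(C)Cc1cc(OCOCC[Si](C)(C)C)c(OCOCC[Si](C)(C)C)cc1OCc1ccccc1 | intermediate
11 | (5R,6R)-6-(ArCH2)-2,3-epoxy-5,6-dimethyl-2-(prop-1-en-2-yl)cyclohexan-1-one (epoxide face undefined) | C[C@@H]1CC2OC2(C(C)=C)C(=O)[C@]1(C)Cc1cc(OCOCC[Si](C)(C)C)c(OCOCC[Si](C)(C)C)cc1OCc1ccccc1 | intermediate
12 | hydrazone of 11 (not isolated) | C[C@@H]1CC2OC2(C(C)=C)C(=NN)[C@]1(C)Cc1cc(OCOCC[Si](C)(C)C)c(OCOCC[Si](C)(C)C)cc1OCc1ccccc1 | intermediate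
13 | (4R,5R)-4-(ArCH2)-3-diazenyl-4,5-dimethyl-2-(prop-1-en-2-yl)cyclohex-2-en-1-ol (not isolated) | C[C@@H]1CC(O)C(C(C)=C)=C(N=N)[C@]1(C)Cc1cc(OCOCC[Si](C)(C)C)c(OCOCC[Si](C)(C)C)cc1OCc1ccccc1 | intermediate
14 | (4R,5R)-4-(ArCH2)-4,5-dimethyl-2-(prop-1-en-2-yl)cyclohex-2-en-1-ol (C1 epimers) | C[C@@H]1CC(O)C(C(C)=C)=C[C@]1(C)Cc1cc(OCOCC[Si](C)(C)C)c(OCOCC[Si](C)(C)C)cc1OCc1ccccc1 | intermediate
15 | (4R,5R)-4-(ArCH2)-4,5-dimethyl-2-(prop-1-en-2-yl)cyclohex-2-en-1-one | C[C@@H]1CC(=O)C(C(C)=C)=C[C@]1(C)Cc1cc(OCOCC[Si](C)(C)C)c(OCOCC[Si](C)(C)C)cc1OCc1ccccc1 | intermediate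
16 | phenyl vinyl sulfone | C=CS(=O)(=O)c1ccccc1 | starting material
17 | (3R,4R,4aS)-4-(ArCH2)-3,4,8-trimethyl-6-(phenylsulfonyl)-3,4,4a,5,6,7-hexahydronaphthalen-1(2H)-one (sulfonyl carbon undefined) | C[C@@H]1CC(=O)C2=C(C)CC(S(=O)(=O)c3ccccc3)C[C@H]2[C@]1(C)Cc1cc(OCOCC[Si](C)(C)C)c(OCOCC[Si](C)(C)C)cc1OCc1ccccc1 | intermediate
18 | lithium (3R,4R,4aS)-4-(ArCH2)-3,4,8,8-tetramethyl-6-(phenylsulfonyl)-2,3,4,4a,5,6,7,8-octahydronaphthalen-1-olate (not isolated) | C[C@@H]1CC(O[Li])=C2[C@@H](CC(S(=O)(=O)c3ccccc3)CC2(C)C)[C@]1(C)Cc1cc(OCOCC[Si](C)(C)C)c(OCOCC[Si](C)(C)C)cc1OCc1ccccc1 | intermediate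
19 | diethyl [(3R,4R,4aS)-4-(ArCH2)-3,4,8,8-tetramethyl-6-(phenylsulfonyl)-2,3,4,4a,5,6,7,8-octahydronaphthalen-1-yl] phosphate | C[C@@H]1CC(OP(=O)(OCC)OCC)=C2[C@@H](CC(S(=O)(=O)c3ccccc3)CC2(C)C)[C@]1(C)Cc1cc(OCOCC[Si](C)(C)C)c(OCOCC[Si](C)(C)C)cc1OCc1ccccc1 | intermediate
20 | 2-(DecCH2)-4,5-bis(SEM-oxy)phenol | C[C@@H]1CC=C2[C@@H](CCCC2(C)C)[C@]1(C)Cc1cc(OCOCC[Si](C)(C)C)c(OCOCC[Si](C)(C)C)cc1O | intermediate
21 | 2-(hydroxymethyl)-6-(DecCH2)-3,4-bis(SEM-oxy)phenol (not isolated) | C[C@@H]1CC=C2[C@@H](CCCC2(C)C)[C@]1(C)Cc1cc(OCOCC[Si](C)(C)C)c(OCOCC[Si](C)(C)C)c(CO)c1O | intermediate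
22 | 2-hydroxy-3-(DecCH2)-5,6-bis(SEM-oxy)benzaldehyde | C[C@@H]1CC=C2[C@@H](CCCC2(C)C)[C@]1(C)Cc1cc(OCOCC[Si](C)(C)C)c(OCOCC[Si](C)(C)C)c(C=O)c1O | intermediate
23 | 2-formyl-6-(DecCH2)-3,4-bis(SEM-oxy)phenyl hydrogen sulfate | C[C@@H]1CC=C2[C@@H](CCCC2(C)C)[C@]1(C)Cc1cc(OCOCC[Si](C)(C)C)c(OCOCC[Si](C)(C)C)c(C=O)c1OS(=O)(=O)O | intermediate
24 | 2-formyl-3,4-dihydroxy-6-{[(1R,2R,8aS)-1,2,5,5-tetramethyl-1,2,3,5,6,7,8,8a-octahydronaphthalen-1-yl]methyl}phenyl hydrogen sulfate | C[C@@H]1CC=C2[C@@H](CCCC2(C)C)[C@]1(C)Cc1cc(O)c(O)c(C=O)c1OS(=O)(=O)O | target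

**Totals and risks**

Total step count: 16. Longest linear sequence: 16 steps (1 → 24); the pulegone branch 6 → 24 is 12 steps.

Step 11 (cycloaddition). The bimolecular cycloaddition may be too slow at the diene terminus next to the quaternary C9, so that dimerisation or polymerisation of the electron-poor dienone takes over; the π-facial bias may also be too small. The fallback replaces the acyl diene by an electron-neutral silyloxyalkyl diene. Setting out from 14, silylation (TBSCl, imidazole, DMF) should give the dienyl silyl ether F1. F1 and 16 (toluene, 130 °C) should give the silyl ether adduct F2. TBAF (THF, 0 °C) should give the allylic alcohol F3, and Dess–Martin oxidation comes back to the route at 17.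

Step 9 (Wharton transposition). Condensation of hydrazine at the C10 carbonyl, which lies between the quaternary C9 and the fully substituted epoxide carbon C5, may be slower than nucleophilic opening of the epoxide. The fallback uses a radical fragmentation instead of a hydrazone. Setting out from 11, NaBH4 (MeOH, 0 °C) should give the epoxy alcohol F4. NaH, CS2, then MeI should give the S-methyl xanthate F5. Bu3SnH/AIBN (benzene, 80 °C, Barton–McCombie conditions) should generate the C10 radical, which opens the epoxide to the C6 alkoxy radical; hydrogen transfer comes back at 14.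

Step 12 (conjugate methylation and enolate trapping). The cuprate may fail to transfer methyl to the fully substituted β-carbon because γ-deprotonation, electron-transfer reduction or 1,2-addition compete, or the hindered enolate may not be phosphorylated on oxygen. The fallback uses allylic substitution instead of conjugate addition. Setting out from 17, Luche reduction (NaBH4, CeCl3, MeOH, −40 °C) should give the allylic alcohol F3. Esterification with picolinic acid (DCC, DMAP, CH2Cl2) should give the picolinate F6. MeMgBr with CuBr·SMe2 (THF, −40 °C) should displace the picolinate in an anti-SN2′ sense at C4 and give the gem-dimethyl Δ5 sulfone F7, which under the conditions of step 13 comes back at 20.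

**Further compounds**

F1 | step 11 | tert-butyldimethylsilyl ether of 14 | C[C@@H]1CC(O[Si](C)(C)C(C)(C)C)C(C(C)=C)=C[C@]1(C)Cc1cc(OCOCC[Si](C)(C)C)c(OCOCC[Si](C)(C)C)cc1OCc1ccccc1
F2 | step 11 | Diels–Alder adduct of F1 and 16 (C6 silyl ether, C4=C5, PhSO2 on C2, 8R,9R,10S) | C[C@@H]1CC(O[Si](C)(C)C(C)(C)C)C2=C(C)CC(S(=O)(=O)c3ccccc3)C[C@H]2[C@]1(C)Cc1cc(OCOCC[Si](C)(C)C)c(OCOCC[Si](C)(C)C)cc1OCc1ccccc1
F3 | step 11 | C6 allylic alcohol corresponding to 17 | C[C@@H]1CC(O)C2=C(C)CC(S(=O)(=O)c3ccccc3)C[C@H]2[C@]1(C)Cc1cc(OCOCC[Si](C)(C)C)c(OCOCC[Si](C)(C)C)cc1OCc1ccccc1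
F4 | step 9 | epoxy alcohol from reduction of 11 at C10 | C[C@@H]1CC2OC2(C(C)=C)C(O)[C@]1(C)Cc1cc(OCOCC[Si](C)(C)C)c(OCOCC[Si](C)(C)C)cc1OCc1ccccc1
F5 | step 9 | S-methyl xanthate of F4 | C[C@@H]1CC2OC2(C(C)=C)C(OC(=S)SC)[C@]1(C)Cc1cc(OCOCC[Si](C)(C)C)c(OCOCC[Si](C)(C)C)cc1OCc1ccccc1
F6 | step 12 | picolinate ester of F3 | C[C@@H]1CC(OC(=O)c3ccccn3)C2=C(C)CC(S(=O)(=O)c3ccccc3)C[C@H]2[C@]1(C)Cc1cc(OCOCC[Si](C)(C)C)c(OCOCC[Si](C)(C)C)cc1OCc1ccccc1
F7 | step 12 | 4,4-dimethyl Δ5 sulfone (19 with H in place of the phosphate) | C[C@@H]1CC=C2[C@@H](CC(S(=O)(=O)c3ccccc3)CC2(C)C)[C@]1(C)Cc1cc(OCOCC[Si](C)(C)C)c(OCOCC[Si](C)(C)C)cc1OCc1ccccc1
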